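Ring C of the upper flavan unit is cut at C4–C4a and C2–C3. C4 is a doubly benzylic carbon between two phloroglucinol rings: the lower ring A can carry the cation while the upper ring A closes onto it. The key step is an oxidative, counter-anion-controlled oxa-Povarov annulation. An aryl oxocarbenium ion (C4a=C8a–O1+=C2), made in the flask with DDQ from a simple aryl benzyl ether, takes up the C3=C4 bond of an E enol gallate held on C6 of benzylated, C8-brominated epicatechin gallate. Both bonds, ring C and the stereocentres C2, C3 and C4 arise in one operation; hydrogenolysis then frees the target.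

Key step: step 9

Assumption: the sense of induction of the chiral acid in step 9 cannot be predicted with confidence; the enantiomer of the acid is chosen in test runs so that 15 is formed.

Step 1
Reactants: 1 (−)-epicatechin
Product: 2 5,7,3',4'-tetra-O-benzyl-(−)-epicatechin
Conditions: BnBr (4.2 equiv), K2CO3, DMF, 0 °C to rt, argon
Reagents that add atoms: benzyl bromide BrCc1ccccc1
Why: Williamson etherification of the four phenols, which carbonate deprotonates while the secondary C3 alcohol stays neutral and unalkylated; C2 and C3 are not touched.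

Step 2
Reactants: 2 5,7,3',4'-tetra-O-benzyl-(−)-epicatechin; 3 3,4,5-tris(benzyloxy)benzoic acid
Product: 4 hepta-O-benzyl-(−)-epicatechin 3-O-gallate
Conditions: DCC, DMAP, CH2Cl2, 0 °C to rt
Reagents that add atoms: none
Why: Steglich esterification of the secondary C3 alcohol with the DCC-activated acid through its acylpyridinium ion; the C3–O bond is not broken, so C3 keeps its R configuration.

Step 3
Reactants: 4 hepta-O-benzyl-(−)-epicatechin 3-O-gallate
Product: 5 8-bromo derivative of 4
Conditions: NBS, CH2Cl2, −78 to 0 °C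
Reagents that add atoms: N-bromosuccinimide O=C1CCC(=O)N1Br
Why: electrophilic aromatic bromination of the phloroglucinol ring A, which for 5,7-di-O-benzyl flavans goes to C8 (between O1 and the 7-benzyloxy group); the bromine later shields C8 against cations.

Step 4
Reactants: 5 8-bromo derivative of 4
Product: 6 8-bromo-6-iodo derivative of 4
Conditions: NIS, TFA (cat.), CH2Cl2–MeCN, 0 °C to rt, dark
Reagents that add atoms: N-iodosuccinimide O=C1CCC(=O)N1I
Why: electrophilic aromatic iodination at C6, the only free position of the still very electron-rich ring A; the dialkoxyphenyl and trialkoxybenzoate rings are far less reactive.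

Step 5
Reactants: 6 8-bromo-6-iodo derivative of 4
Product: 7 8-bromo-6-[(E)-2-(pinacolboryl)vinyl] derivative of 4
Conditions: vinylboronic acid pinacol ester, Pd(OAc)2 (5 mol %), PPh3, n-Bu3N, toluene, 90 °C
Reagents that add atoms: 4,4,5,5-tetramethyl-2-vinyl-1,3,2-dioxaborolane C=CB1OC(C)(C)C(C)(C)O1
Why: Mizoroki–Heck reaction in which the vinylboronate keeps its boron, because an amine base without water or alkoxide suppresses Suzuki transmetalation; syn β-hydride elimination gives the E alkene, and the C–I bond adds to zerovalent palladium much faster than the hindered C8–Br bond.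

Step 6
Reactants: 7 8-bromo-6-[(E)-2-(pinacolboryl)vinyl] derivative of 4
Product: 8 potassium (E)-alkenyltrifluoroborate
Conditions: KHF2, MeOH–H2O, rt
Reagents that add atoms: potassium hydrogen difluoride F.[F-].[K+]
Why: standard conversion of a pinacol boronate into its trifluoroborate salt, with retention of the E geometry.

Step 7
Reactants: 8 potassium (E)-alkenyltrifluoroborate; 3 3,4,5-tris(benzyloxy)benzoic acid
Product: 9 (E)-enol gallate of the lower unit
Conditions: CuBr (20 mol %), DMAP, 4 Å MS, O2 (1 atm), CH2Cl2, rt to 40 °C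
Reagents that add atoms: none
Why: Chan–Lam-type oxidative copper-catalysed C–O coupling of an alkenyltrifluoroborate with a carboxylic acid, which is stereoretentive and should give the E enol ester.

Step 8
Reactants: 10 3,5-bis(benzyloxy)phenol; 11 3,4-bis(benzyloxy)benzyl chloride
Product: 12 3,5-bis(benzyloxy)phenyl 3,4-bis(benzyloxy)benzyl ether
Conditions: K2CO3, NaI (cat.), DMF, rt
Reagents that add atoms: none
Why: Williamson ether synthesis; the phenoxide of a 3,5-dialkoxyphenol under carbonate in DMF alkylates on oxygen.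

Step 9
Reactants: 12 3,5-bis(benzyloxy)phenyl 3,4-bis(benzyloxy)benzyl ether; 9 (E)-enol gallate of the lower unit
Product: 15 tetradeca-O-benzyl lower-unit-8-bromo procyanidin B-5 3,3'-di-O-gallate, via aryl oxocarbenium ion pair 13 (not isolated), via dioxolanylium ion 14 (not isolated)
Conditions: (a) 12 (1.25 equiv), DDQ (1.2 equiv), 4 Å MS, CH2Cl2, 0 °C to rt; (b) toluene, −78 °C, then 9 (1.0 equiv), IDPi acid (confined BINOL-derived N-triflyl imidodiphosphorimidate, 10 mol %; the antipode that gives the 2R,3R upper unit of 15), −78 to −40 °C; Et3N quench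
Reagents that add atoms: none
Why: Proposed new method: DDQ abstracts hydride from the dialkoxybenzylic CH2 of 12 to give the E aryl oxocarbenium ion 13, a cationic 2-oxadiene (C4a=C8a–O1+=C2) that the chiral acid pairs with its confined anion while DDQH− is protonated; the oxygen-bearing alkene carbon of 9 then adds to C2 (Prins step, C2–C3 bond), the resulting C4 cation, stabilised by the lower ring A, is held by the gallate carbonyl as trans-dioxolanylium ion 14, and the upper ring A closes onto C4 (Friedel–Crafts step, C4–C4a bond) with loss of a proton. The closest known reaction types are the SnCl4-promoted oxa-Povarov reaction of aryl oxocarbenium ions with styrenes, the DDQ-mediated oxidative generation of oxocarbenium ions from benzylic ethers for Prins-type trapping, and the chiral-acid-controlled Povarov reaction of N-aryl iminium ions. Ring C closes as a formal inverse-electron-demand [4+2] annulation whose second stage is a six-membered Friedel–Crafts closure, exo-tet at C4 (the leaving oxygen of 14 stays outside the ring) with the arene bond C4a=C8a inside the new ring. C2 and C3: the E oxocarbenium ion and an endo gallate (carbonyl oxygen over the cation, the bulky 2,6-dibenzyloxyaryl group exo) should give the 2,3-cis relation, and the chiral anion shields one face of 13 so that both become R. C4: anti opening of 14 by the arene, reinforced by peri strain with the C5 benzyloxy group, places the lower unit trans to the C3 ester (3,4-trans, 4β), which also carries over the E geometry of 9. The step needs attack through C3 and not C4 of the alkene (secured because the 2,4,6-trioxygenated aryl group stabilises the C4 cation far better than the acyloxy group would stabilise a C3 cation), no arylation at C8 of the lower unit (blocked by bromine) and no oxidation of 9 (DDQ is used up before 9 is added), and since the remote lower-unit stereocentres give no bias, any upper-unit antipode is a diastereomer that chromatography removes.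

Step 10
Reactants: 15 tetradeca-O-benzyl lower-unit-8-bromo procyanidin B-5 3,3'-di-O-gallate
Product: 16 procyanidin B-5 3,3'-di-O-gallate
Conditions: H2 (1 atm), Pd(OH)2/C, Et3N, THF–MeOH–H2O, rt; filtration, lyophilisation, reverse-phase HPLC
Reagents that add atoms: none
Why: hydrogenolysis of the fourteen benzyl ethers together with hydrodebromination of the C8 bromide of the lower unit; the two gallate esters, the interflavan bond and the ring C ethers should survive, and no stereocenter is touched.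

Compound list

1 | (−)-epicatechin, (2R,3R)-2-(3,4-dihydroxyphenyl)chroman-3,5,7-triol | O[C@@H]1Cc2c(O)cc(O)cc2O[C@@H]1c1ccc(O)c(O)c1 | starting material
2 | 5,7,3',4'-tetra-O-benzyl-(−)-epicatechin, (2R,3R)-5,7-bis(benzyloxy)-2-[3,4-bis(benzyloxy)phenyl]chroman-3-ol | O[C@@H]1Cc2c(OCc3ccccc3)cc(OCc3ccccc3)cc2O[C@@H]1c1ccc(OCc2ccccc2)c(OCc2ccccc2)c1 | intermediate
3 | 3,4,5-tris(benzyloxy)benzoic acid | OC(=O)c1cc(OCc2ccccc2)c(OCc2ccccc2)c(OCc2ccccc2)c1 | starting material
4 | hepta-O-benzyl-(−)-epicatechin 3-O-gallate, (2R,3R)-5,7-bis(benzyloxy)-2-[3,4-bis(benzyloxy)phenyl]chroman-3-yl 3,4,5-tris(benzyloxy)benzoate | O=C(O[C@@H]1Cc2c(OCc3ccccc3)cc(OCc3ccccc3)cc2O[C@@H]1c1ccc(OCc2ccccc2)c(OCc2ccccc2)c1)c1cc(OCc2ccccc2)c(OCc2ccccc2)c(OCc2ccccc2)c1 | intermediate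
5 | 8-bromo derivative of 4 (Br on ring A between O1 and the 7-benzyloxy group) | O=C(O[C@@H]1Cc2c(OCc3ccccc3)cc(OCc3ccccc3)c(Br)c2O[C@@H]1c1ccc(OCc2ccccc2)c(OCc2ccccc2)c1)c1cc(OCc2ccccc2)c(OCc2ccccc2)c(OCc2ccccc2)c1 | intermediate
6 | 8-bromo-6-iodo derivative of 4 (I between the 5- and 7-benzyloxy groups) | O=C(O[C@@H]1Cc2c(OCc3ccccc3)c(I)c(OCc3ccccc3)c(Br)c2O[C@@H]1c1ccc(OCc2ccccc2)c(OCc2ccccc2)c1)c1cc(OCc2ccccc2)c(OCc2ccccc2)c(OCc2ccccc2)c1 | intermediate
7 | 8-bromo-6-[(E)-2-(4,4,5,5-tetramethyl-1,3,2-dioxaborolan-2-yl)vinyl] derivative of 4 | O=C(O[C@@H]1Cc2c(OCc3ccccc3)c(/C=C/B3OC(C)(C)C(C)(C)O3)c(OCc3ccccc3)c(Br)c2O[C@@H]1c1ccc(OCc2ccccc2)c(OCc2ccccc2)c1)c1cc(OCc2ccccc2)c(OCc2ccccc2)c(OCc2ccccc2)c1 | intermediate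
8 | potassium (E)-2-(8-bromo-hepta-O-benzyl-epicatechin gallate-6-yl)vinyltrifluoroborate | O=C(O[C@@H]1Cc2c(OCc3ccccc3)c(/C=C/[B-](F)(F)F)c(OCc3ccccc3)c(Br)c2O[C@@H]1c1ccc(OCc2ccccc2)c(OCc2ccccc2)c1)c1cc(OCc2ccccc2)c(OCc2ccccc2)c(OCc2ccccc2)c1.[K+] | intermediate
9 | (E)-2-(8-bromo-hepta-O-benzyl-epicatechin gallate-6-yl)vinyl 3,4,5-tris(benzyloxy)benzoate (E enol gallate on C6 of the lower unit) | O=C(O[C@@H]1Cc2c(OCc3ccccc3)c(/C=C/OC(=O)c3cc(OCc4ccccc4)c(OCc4ccccc4)c(OCc4ccccc4)c3)c(OCc3ccccc3)c(Br)c2O[C@@H]1c1ccc(OCc2ccccc2)c(OCc2ccccc2)c1)c1cc(OCc2ccccc2)c(OCc2ccccc2)c(OCc2ccccc2)c1 | intermediate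
10 | 3,5-bis(benzyloxy)phenol | Oc1cc(OCc2ccccc2)cc(OCc2ccccc2)c1 | starting material
11 | 3,4-bis(benzyloxy)benzyl chloride | ClCc1ccc(OCc2ccccc2)c(OCc2ccccc2)c1 | starting material
12 | 1,3-bis(benzyloxy)-5-{[3,4-bis(benzyloxy)benzyl]oxy}benzene | c1(OCc2ccc(OCc3ccccc3)c(OCc3ccccc3)c2)cc(OCc2ccccc2)cc(OCc2ccccc2)c1 | intermediate
13 | (E)-[3,4-bis(benzyloxy)benzylidene][3,5-bis(benzyloxy)phenyl]oxonium, shown as its 2,3-dichloro-5,6-dicyano-4-hydroxyphenoxide (DDQH−) ion pair; the anion is exchanged for the chiral acid anion in the flask | c1(/[O+]=C/c2ccc(OCc3ccccc3)c(OCc3ccccc3)c2)cc(OCc2ccccc2)cc(OCc2ccccc2)c1.[O-]c1c(Cl)c(Cl)c(O)c(C#N)c1C#N | intermediate (not isolated)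
14 | trans-4,5-disubstituted 2-[3,4,5-tris(benzyloxy)phenyl]-1,3-dioxolan-2-ylium ion: C4 of the ring carries the lower unit (through its C6), C5 carries the (R)-CH[3,4-bis(benzyloxy)phenyl][O-3,5-bis(benzyloxy)phenyl] group; shown as DDQH− salt | c1(O[C@H](c2ccc(OCc3ccccc3)c(OCc3ccccc3)c2)[C@@H]2OC(c3cc(OCc4ccccc4)c(OCc4ccccc4)c(OCc4ccccc4)c3)=[O+][C@H]2c2c(OCc3ccccc3)c(Br)c3c(c2OCc4ccccc4)C[C@@H](OC(=O)c2cc(OCc4ccccc4)c(OCc4ccccc4)c(OCc4ccccc4)c2)[C@@H](c2ccc(OCc4ccccc4)c(OCc4ccccc4)c2)O3)cc(OCc2ccccc2)cc(OCc2ccccc2)c1.[O-]c1c(Cl)c(Cl)c(O)c(C#N)c1C#N | intermediate (not isolated)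
15 | tetradeca-O-benzyl ether of procyanidin B-5 3,3'-di-O-gallate carrying Br at C8 of the lower unit: upper unit 2R,3R with 2,3-cis and 3,4-trans (4β) substituents, C4 bonded to C6 of the lower (2R,3R) unit, both C3 oxygens as 3,4,5-tris(benzyloxy)benzoates | O=C(O[C@@H]1[C@@H](c2c(OCc3ccccc3)c(Br)c3c(c2OCc4ccccc4)C[C@@H](OC(=O)c2cc(OCc4ccccc4)c(OCc4ccccc4)c(OCc4ccccc4)c2)[C@@H](c2ccc(OCc4ccccc4)c(OCc4ccccc4)c2)O3)c2c(OCc3ccccc3)cc(OCc3ccccc3)cc2O[C@@H]1c1ccc(OCc2ccccc2)c(OCc2ccccc2)c1)c1cc(OCc2ccccc2)c(OCc2ccccc2)c(OCc2ccccc2)c1 | intermediate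
16 | procyanidin B-5 3,3'-di-O-gallate, epicatechin gallate-(4β→6)-epicatechin gallate, upper unit 2R,3R,4S, lower unit 2R,3R | O=C(O[C@@H]1[C@@H](c2c(O)cc3c(c2O)C[C@@H](OC(=O)c2cc(O)c(O)c(O)c2)[C@@H](c2ccc(O)c(O)c2)O3)c2c(O)cc(O)cc2O[C@@H]1c1ccc(O)c(O)c1)c1cc(O)c(O)c(O)c1 | target

Total step count: 10. Longest linear sequence: 9 steps (steps 1 to 7, then 9 and 10).

Steps most likely to fail

Step 9 (carries the label). The oxocarbenium ion may be consumed by intermolecular arylation by the electron-rich rings present (self-condensation and oligomer formation). Facial and endo/exo discrimination by the chiral anion may be weak for such large benzylated partners, and the Prins adduct may be trapped before ring closure. The fallback uses known flavan C4 cation chemistry, sets out from compound 2 and comes back at compound 15. DDQ with 2-ethoxyethanol in CH2Cl2 converts 2 into 5,7,3',4'-tetra-O-benzyl-4β-(2-ethoxyethoxy)-(−)-epicatechin F1. Steglich esterification with acid 3 (DCC, DMAP, CH2Cl2) gives the 4β-(2-ethoxyethoxy) 3-O-gallate F2. TMSOTf (cat.) in CH2Cl2 at −78 °C ionises F2 at C4, and C6 of compound 5, the only free position of its ring A, attacks trans to the participating C3 gallate to give 15. In this variant C2 and C3 of the upper unit come from the chiral pool and only the C4–C6 bond is formed.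

Step 7. The electron-rich styryl trifluoroborate may undergo protodeboronation or oxidative homocoupling, and the E geometry may erode during the copper-mediated C–O coupling. The fallback goes through the aldehyde oxidation level, sets out from compound 7 and comes back at compound 9. Oxidation of the C–B bond of 7 (NaBO3·4H2O, THF–H2O) gives the (lower unit-6-yl)acetaldehyde F3. Acid 3 is converted with oxalyl chloride and catalytic DMF into 3,4,5-tris(benzyloxy)benzoyl chloride F4. O-Acylation of the enol form of F3 with F4 (Et3N, DMAP, CH2Cl2) should give 9 together with the Z isomer of compound 9 F5. The two ortho benzyloxy groups disfavour the Z form, so iodine-catalysed equilibration followed by chromatography should deliver 9.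

Step 5. Vinyl transfer by a Suzuki pathway, reduction of the C–I bond or insertion into the C8–Br bond may compete at the di-ortho-substituted iodide. The fallback builds the alkenylboronate from an alkyne, sets out from compound 6 and comes back at compound 7. Sonogashira coupling of 6 with trimethylsilylacetylene (Pd(PPh3)2Cl2, CuI, Et3N, THF) gives the 6-(trimethylsilylethynyl) compound F6. Buffered TBAF (AcOH, THF) gives the 6-ethynyl compound F7. Hydroboration with pinacolborane catalysed by Cp2Zr(H)Cl (syn, anti-Markovnikov) gives the E alkenylboronate 7.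

Further compounds

F1 | step 9 | 5,7,3',4'-tetra-O-benzyl-4β-(2-ethoxyethoxy)-(−)-epicatechin | O[C@@H]1[C@@H](OCCOCC)c2c(OCc3ccccc3)cc(OCc3ccccc3)cc2O[C@@H]1c1ccc(OCc2ccccc2)c(OCc2ccccc2)c1
F2 | step 9 | 5,7,3',4'-tetra-O-benzyl-4β-(2-ethoxyethoxy)-(−)-epicatechin 3-O-[3,4,5-tris(benzyloxy)benzoate] | O=C(O[C@@H]1[C@@H](OCCOCC)c2c(OCc3ccccc3)cc(OCc3ccccc3)cc2O[C@@H]1c1ccc(OCc2ccccc2)c(OCc2ccccc2)c1)c1cc(OCc2ccccc2)c(OCc2ccccc2)c(OCc2ccccc2)c1
F3 | step 7 | 2-(8-bromo-hepta-O-benzyl-epicatechin gallate-6-yl)acetaldehyde | O=C(O[C@@H]1Cc2c(OCc3ccccc3)c(CC=O)c(OCc3ccccc3)c(Br)c2O[C@@H]1c1ccc(OCc2ccccc2)c(OCc2ccccc2)c1)c1cc(OCc2ccccc2)c(OCc2ccccc2)c(OCc2ccccc2)c1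
F4 | step 7 | 3,4,5-tris(benzyloxy)benzoyl chloride | O=C(Cl)c1cc(OCc2ccccc2)c(OCc2ccccc2)c(OCc2ccccc2)c1
F5 | step 7 | Z isomer of compound 9 | O=C(O[C@@H]1Cc2c(OCc3ccccc3)c(/C=C\OC(=O)c3cc(OCc4ccccc4)c(OCc4ccccc4)c(OCc4ccccc4)c3)c(OCc3ccccc3)c(Br)c2O[C@@H]1c1ccc(OCc2ccccc2)c(OCc2ccccc2)c1)c1cc(OCc2ccccc2)c(OCc2ccccc2)c(OCc2ccccc2)c1
F6 | step 5 | 8-bromo-6-(trimethylsilylethynyl) derivative of 4 | O=C(O[C@@H]1Cc2c(OCc3ccccc3)c(C#C[Si](C)(C)C)c(OCc3ccccc3)c(Br)c2O[C@@H]1c1ccc(OCc2ccccc2)c(OCc2ccccc2)c1)c1cc(OCc2ccccc2)c(OCc2ccccc2)c(OCc2ccccc2)c1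
F7 | step 5 | 8-bromo-6-ethynyl derivative of 4 | O=C(O[C@@H]1Cc2c(OCc3ccccc3)c(C#C)c(OCc3ccccc3)c(Br)c2O[C@@H]1c1ccc(OCc2ccccc2)c(OCc2ccccc2)c1)c1cc(OCc2ccccc2)c(OCc2ccccc2)c(OCc2ccccc2)c1
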